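**Strategy.** The route rests on building the phloroglucinol ring (C4a, C5, C6, C7, C8, C8a) from open-chain pieces instead of acylating a phloroglucinol. Its oxygens alternate, and the one that differs, O1 on C8a, sits between the C4 arm on C4a and the acyl carbon on C8; a cyclobutenone–ynol ether benzannulation delivers exactly this pattern. In one thermal operation a 3-ethoxycyclobutenone that carries the C4 stereocentre (from a desymmetrised 3-phenylglutaric anhydride) and a silyl-protected 1-ethoxyalkyn-3-ol give the pentasubstituted benzene ring with the C8a hydroxyl as its only free phenol. Lactonisation onto that phenol, carbinol oxidation and ether cleavage complete the target.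

Key step: step 6

Assumption: the quinidine-derived sulfonamide catalyst of step 1 is taken to give the (S)-hemiester; the sense is to be checked on 2 by optical rotation, and the quinine-derived pseudoenantiomer is used under the same conditions if it proves opposite.

**Step 1**
Reactants: 1 3-phenylglutaric anhydride
Product: 2 (3S)-5-methoxy-5-oxo-3-phenylpentanoic acid
Conditions: MeOH (10 equiv), quinidine-derived 9-amino-9-deoxy-epi-cinchona 3,5-bis(trifluoromethyl)benzenesulfonamide (10 mol %), MTBE, –20 °C; acid wash; recrystallisation if the enantiomeric purity needs raising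
Reagents that add atoms: methanol, CO
Why: Organocatalytic alcoholytic desymmetrisation of a meso anhydride, in which the bifunctional catalyst holds the anhydride by its sulfonamide N–H and its quinuclidine delivers methanol to one enantiotopic carbonyl, sets the stereocentre (the later C4) as S, the ester arm being the later C3–C2 unit and the acid arm the later C4a.

**Step 2**
Reactants: 2 (3S)-5-methoxy-5-oxo-3-phenylpentanoic acid
Product: 3 methyl (3R)-5-chloro-5-oxo-3-phenylpentanoate (same spatial arrangement; the descriptor changes by priority only)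
Conditions: (COCl)2 (1.2 equiv), DMF (cat.), CH2Cl2, 0 °C to rt; evaporate, strip with toluene, use at once
Reagents that add atoms: oxalyl chloride, ClC(=O)C(=O)Cl
Why: Vilsmeier-type acid chloride formation leaves the ester and the stereocentre (beta to both carbonyls) untouched, and the chloride is never heated so that ester/acid chloride interchange through a cyclic acyloxonium ion, which would swap the two arms and erode the enantiomeric purity, is avoided.

**Step 3**
Reactants: 3 methyl (3R)-5-chloro-5-oxo-3-phenylpentanoate; 4 ethoxyacetylene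
Product: 6 methyl (3R)-3-(2-ethoxy-4-oxocyclobut-2-en-1-yl)-3-phenylpropanoate (both epimers at the ring carbon), via aldoketene 5 (not isolated)
Conditions: 3 added over 6 h to 4 (3 equiv) and Et3N (1.3 equiv), Et2O, rt, then 12 h; filter; chromatography on Et3N-deactivated silica
Reagents that add atoms: none
Why: Dehydrochlorination gives aldoketene 5, which is trapped in a (2+2) ketene–ynol ether cycloaddition where the nucleophilic CH carbon of 4 bonds to the ketene carbonyl carbon, so the ethoxy group ends on C3 and the chiral arm on C4 of the cyclobutenone; slow addition into excess 4 works against ketene dimerisation, and the new ring stereocentre is lost later on aromatisation.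

**Step 4**
Reactants: 4 ethoxyacetylene; 7 3-phenylpropanal
Product: 9 1-ethoxy-5-phenylpent-1-yn-3-ol (racemic), via lithium ethoxyacetylide 8 (not isolated)
Conditions: 4 (1.2 equiv), n-BuLi (1.15 equiv), THF, –78 °C; then 7, –78 to –40 °C; H2O quench; crude product used directly
Reagents that add atoms: none
Why: 1,2-Addition of a lithium alkoxyacetylide to an aldehyde at low temperature outruns enolisation of 7; the work-up is kept free of acid because such adducts undergo Meyer–Schuster rearrangement to enoates, and the carbinol stereocentre is removed later by oxidation.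

**Step 5**
Reactants: 9 1-ethoxy-5-phenylpent-1-yn-3-ol
Product: 10 tert-butyl[(1-ethoxy-5-phenylpent-1-yn-3-yl)oxy]dimethylsilane (racemic)
Conditions: TBSCl (1.3 equiv), imidazole (2.5 equiv), DMF, 0 °C to rt; chromatography on Et3N-deactivated silica
Reagents that add atoms: tert-butyldimethylsilyl chloride, CC(C)(C)[Si](C)(C)Cl
Why: Imidazole-mediated O-silylation runs under basic conditions that the acid-labile ynol ether tolerates, and the silyl ether masks the hydroxyl that would otherwise add to the ketenes of the next step.

**Step 6**
Reactants: 6 methyl (3R)-3-(2-ethoxy-4-oxocyclobut-2-en-1-yl)-3-phenylpropanoate; 10 tert-butyl[(1-ethoxy-5-phenylpent-1-yn-3-yl)oxy]dimethylsilane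
Product: 15 methyl (3S)-3-[3-(1-{[tert-butyl(dimethyl)silyl]oxy}-3-phenylpropyl)-4,6-diethoxy-2-hydroxyphenyl]-3-phenylpropanoate (both carbinol epimers), via 3-ethoxy vinylketene 11 (not isolated), via vinylcyclobutenone 12 (not isolated), via dienylketene 13 (not isolated), via cyclohexadienone 14 (not isolated)
Conditions: 10 (1.5 equiv), toluene (0.3 M), degassed, sealed tube, 80–85 °C; rapid chromatography on Et3N-deactivated silica
Reagents that add atoms: none
Why: Heating should open 6 by reversible 4π electrocyclic cleavage, the C4 arm turning outward, to vinylketene 11, whose ketene C=C adds to ynol ether 10 in a (2+2) cycloaddition (forming C8a–C8 and C7–C6) to give 12; a second 4π opening leads to dienylketene 13. The closest known reaction is the Danheiser benzannulation of cyclobutenones with alkoxyalkynes, which gives resorcinol monoethers; the 3-ethoxy group on the cyclobutenone adds the third oxygen. The benzene ring closes by thermal 6π electrocyclisation of 13 (forming C8a–C4a) to cyclohexadienone 14, which tautomerises to the phenol. No new stereocentre survives: the ring CH of 14 is lost on tautomerisation, the carbinol epimers are carried on, and the C4 stereocentre is a spectator of a neutral pericyclic cascade. The step needs the regiochemistry of the ketene–alkyne union, which is secured by the polarisation of 10: the carbon remote from ethoxy is the nucleophile and bonds to the ketene carbonyl carbon, so the carbinol chain ends ortho and the ethoxy group meta to the new hydroxyl. Outward rotation of the arm rules out a 1,5-hydrogen shift in 11, the temperature stays below that of retro-ene loss of ethylene from the ethyl ynol ether, and excess 10 intercepts 11 before it dimerises or acylates the product phenol.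

**Step 7**
Reactants: 15 methyl (3S)-3-[3-(1-{[tert-butyl(dimethyl)silyl]oxy}-3-phenylpropyl)-4,6-diethoxy-2-hydroxyphenyl]-3-phenylpropanoate
Product: 16 (4S)-8-(1-{[tert-butyl(dimethyl)silyl]oxy}-3-phenylpropyl)-5,7-diethoxy-4-phenyl-3,4-dihydro-2H-chromen-2-one
Conditions: 2-hydroxypyridine (0.3 equiv), 4 Å MS, toluene, 90 °C
Reagents that add atoms: none
Why: Lactonisation by intramolecular transesterification of the only free phenol onto the methyl ester closes the lactone ring O1–C2 (6-exo-trig acyl substitution), helped by the conformational lock of the C4 phenyl and C5 ethoxy groups and pulled by uptake of methanol on the sieves, while 2-hydroxypyridine acts as a neutral proton shuttle so that the ionisable benzylic silyl ether sees neither acid nor base.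

**Step 8**
Reactants: 16 (4S)-8-(1-{[tert-butyl(dimethyl)silyl]oxy}-3-phenylpropyl)-5,7-diethoxy-4-phenyl-3,4-dihydro-2H-chromen-2-one
Product: 17 (4S)-5,7-diethoxy-8-(1-hydroxy-3-phenylpropyl)-4-phenyl-3,4-dihydro-2H-chromen-2-one (both carbinol epimers)
Conditions: n-Bu4NF (2 equiv), AcOH (2 equiv), THF, 0 °C to rt
Reagents that add atoms: none
Why: Fluoride-induced desilylation buffered with acetic acid frees the secondary benzylic alcohol without free alkoxide or strong acid, so the aryl lactone is not opened and the electron-rich benzylic position is not ionised.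

**Step 9**
Reactants: 17 (4S)-5,7-diethoxy-8-(1-hydroxy-3-phenylpropyl)-4-phenyl-3,4-dihydro-2H-chromen-2-one
Product: 18 (4S)-5,7-diethoxy-4-phenyl-8-(3-phenylpropanoyl)-3,4-dihydro-2H-chromen-2-one
Conditions: Dess–Martin periodinane (1.5 equiv), NaHCO3 (5 equiv), CH2Cl2, 0 °C to rt
Reagents that add atoms: none
Why: Dess–Martin oxidation turns the hindered benzylic carbinol into the aryl ketone under buffered, near-neutral conditions and removes the carbinol stereocentre, while hydride-abstracting oxidants such as DDQ are avoided because they could dehydrogenate the doubly benzylic C4–H.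

**Step 10**
Reactants: 18 (4S)-5,7-diethoxy-4-phenyl-8-(3-phenylpropanoyl)-3,4-dihydro-2H-chromen-2-one
Product: 19 (4S)-5,7-dihydroxy-4-phenyl-8-(3-phenylpropanoyl)-3,4-dihydro-2H-chromen-2-one (CNP0321593.1)
Conditions: BBr3 (5 equiv), CH2Cl2, –78 to 0 °C; cold pH 7 phosphate buffer quench, prompt extraction
Reagents that add atoms: none
Why: Lewis acid ether cleavage with BBr3 (bromide attack on the ethyl group of the boron-complexed ether) should remove both ethyl groups, the C7 ether being helped by chelation to the C8 ketone, whereas the aryl lactone has no O-alkyl bond to cleave, and the cold neutral quench is meant to prevent acid-promoted shift of the lactone to O5 and to leave C4 untouched.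

**Compound list**
1 | 3-phenylglutaric anhydride (4-phenyloxane-2,6-dione) | O=C1CC(c2ccccc2)CC(=O)O1 | starting material
2 | (3S)-5-methoxy-5-oxo-3-phenylpentanoic acid | COC(=O)C[C@@H](c1ccccc1)CC(=O)O | intermediate
3 | methyl (3R)-5-chloro-5-oxo-3-phenylpentanoate | COC(=O)C[C@@H](c1ccccc1)CC(=O)Cl | intermediate
4 | ethoxyacetylene | CCOC#C | starting material
5 | methyl (3R)-5-oxo-3-phenylpent-4-enoate (aldoketene) | COC(=O)C[C@@H](c1ccccc1)C=C=O | intermediate
6 | methyl (3R)-3-(2-ethoxy-4-oxocyclobut-2-en-1-yl)-3-phenylpropanoate, epimers at the ring carbon | COC(=O)C[C@@H](c1ccccc1)C1C(=O)C=C1OCC | intermediate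
7 | 3-phenylpropanal | O=CCCc1ccccc1 | starting material
8 | lithium ethoxyacetylide | [Li]C#COCC | intermediate
9 | 1-ethoxy-5-phenylpent-1-yn-3-ol (racemic) | CCOC#CC(O)CCc1ccccc1 | intermediate
10 | tert-butyl[(1-ethoxy-5-phenylpent-1-yn-3-yl)oxy]dimethylsilane (racemic) | CCOC#CC(O[Si](C)(C)C(C)(C)C)CCc1ccccc1 | intermediate
11 | methyl (3R,4Z)-5-ethoxy-7-oxo-3-phenylhepta-4,6-dienoate (3-ethoxy vinylketene) | COC(=O)C[C@@H](c1ccccc1)/C=C(OCC)/C=C=O | intermediate
12 | 4-vinylcyclobutenone: 3-ethoxy-2-(1-silyloxy-3-phenylpropyl)cyclobut-2-enone carrying at C4 the 1-ethoxyvinyl group that bears the chiral ester arm | COC(=O)C[C@@H](c1ccccc1)/C=C(OCC)/C1C(=O)C(C(O[Si](C)(C)C(C)(C)C)CCc2ccccc2)=C1OCC | intermediate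
13 | dienylketene: 3,5-diethoxy-2-(1-silyloxy-3-phenylpropyl)hexa-1,3,5-trien-1-one with the chiral ester arm on C6 | COC(=O)C[C@@H](c1ccccc1)/C=C(OCC)/C=C(OCC)\C(=C=O)C(O[Si](C)(C)C(C)(C)C)CCc1ccccc1 | intermediate
14 | 3,5-diethoxy-2-(1-silyloxy-3-phenylpropyl)cyclohexa-2,4-dienone with the chiral ester arm on C6 | COC(=O)C[C@@H](c1ccccc1)C1C(OCC)=CC(OCC)=C(C(O[Si](C)(C)C(C)(C)C)CCc2ccccc2)C1=O | intermediate
15 | methyl (3S)-3-[3-(1-{[tert-butyl(dimethyl)silyl]oxy}-3-phenylpropyl)-4,6-diethoxy-2-hydroxyphenyl]-3-phenylpropanoate, carbinol epimers | COC(=O)C[C@@H](c1ccccc1)c1c(OCC)cc(OCC)c(C(O[Si](C)(C)C(C)(C)C)CCc2ccccc2)c1O | intermediate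
16 | (4S)-8-(1-{[tert-butyl(dimethyl)silyl]oxy}-3-phenylpropyl)-5,7-diethoxy-4-phenyl-3,4-dihydro-2H-chromen-2-one, carbinol epimers | O=C1C[C@@H](c2ccccc2)c2c(OCC)cc(OCC)c(C(O[Si](C)(C)C(C)(C)C)CCc3ccccc3)c2O1 | intermediate
17 | (4S)-5,7-diethoxy-8-(1-hydroxy-3-phenylpropyl)-4-phenyl-3,4-dihydro-2H-chromen-2-one, carbinol epimers | O=C1C[C@@H](c2ccccc2)c2c(OCC)cc(OCC)c(C(O)CCc3ccccc3)c2O1 | intermediate
18 | (4S)-5,7-diethoxy-4-phenyl-8-(3-phenylpropanoyl)-3,4-dihydro-2H-chromen-2-one | O=C1C[C@@H](c2ccccc2)c2c(OCC)cc(OCC)c(C(=O)CCc3ccccc3)c2O1 | intermediate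
19 | (4S)-5,7-dihydroxy-4-phenyl-8-(3-phenylpropanoyl)-3,4-dihydro-2H-chromen-2-one | O=C1C[C@@H](c2ccccc2)c2c(O)cc(O)c(C(=O)CCc3ccccc3)c2O1 | target

**Totals.** Total step count: 10. Longest linear sequence: 8 steps (steps 1, 2, 3, 6, 7, 8, 9, 10 from anhydride 1); the ynol ether branch (steps 4 and 5) joins at step 6.

**Steps most likely to fail**

Step 6. The hindered internal ynol ether may capture the vinylketene too slowly. Vinylketene dimerisation, retro-ene loss of ethylene from the ynol ether, or loss of silanol from the new ortho-hydroxybenzylic ether could then take over. The fallback sets out from 6 and 4 and installs the acyl group by oxygen-to-carbon migration instead of on the alkyne.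
- The benzannulation is run with terminal ethoxyacetylene 4 itself (excess, toluene, 80 °C, sealed tube), which should give methyl (3S)-3-(2,4-diethoxy-6-hydroxyphenyl)-3-phenylpropanoate F1, with C8 unsubstituted.
- O-Acylation of the crude phenol with 3-phenylpropanoyl chloride (Et3N, DMAP, CH2Cl2, 0 °C) should give methyl (3S)-3-[2,4-diethoxy-6-(3-phenylpropanoyloxy)phenyl]-3-phenylpropanoate F2.
- A TiCl4-promoted Fries rearrangement (1,2-dichloroethane, 0 to 40 °C) should move the acyl group to the only free ortho carbon, C8, held there as the titanium chelate, giving methyl (3S)-3-[4,6-diethoxy-2-hydroxy-3-(3-phenylpropanoyl)phenyl]-3-phenylpropanoate F3. Migration to the para carbon C6 is the selectivity to watch.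
- Lactonisation (TsOH cat., toluene, 80 °C) rejoins the route at 18.

Step 7. Acyl transfer from an unactivated methyl ester to a hindered phenol may be sluggish, and prolonged heating could cause loss of silanol through an ortho-quinone methide. The fallback sets out from 15. Saponification (LiOH, THF/H2O, 0 °C to rt, work-up at pH 5) should give (3S)-3-[3-(1-{[tert-butyl(dimethyl)silyl]oxy}-3-phenylpropyl)-4,6-diethoxy-2-hydroxyphenyl]-3-phenylpropanoic acid F4. Dehydrative lactonisation with EDC·HCl and DMAP (CH2Cl2, 0 °C to rt) then rejoins the route at 16.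

Step 1. Discrimination of the enantiotopic carbonyls may be incomplete, or of the unwanted sense, leaving 2 short of the enantiomeric purity a single-enantiomer target needs. The fallback sets out from 1 and replaces asymmetric catalysis by classical resolution. Uncatalysed methanolysis (MeOH, reflux) gives racemic 5-methoxy-5-oxo-3-phenylpentanoic acid F5. Fractional crystallisation with 1-phenylethylamine, whichever enantiomer forms the less soluble salt with the (S)-acid, should give 1-phenylethylammonium (3S)-5-methoxy-5-oxo-3-phenylpentanoate F6. Acidification (aq. HCl, EtOAc) rejoins the route at 2.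

**Further compounds**
F1 | step 6 | methyl (3S)-3-(2,4-diethoxy-6-hydroxyphenyl)-3-phenylpropanoate | COC(=O)C[C@@H](c1ccccc1)c1c(OCC)cc(OCC)cc1O
F2 | step 6 | methyl (3S)-3-[2,4-diethoxy-6-(3-phenylpropanoyloxy)phenyl]-3-phenylpropanoate | COC(=O)C[C@@H](c1ccccc1)c1c(OCC)cc(OCC)cc1OC(=O)CCc1ccccc1
F3 | step 6 | methyl (3S)-3-[4,6-diethoxy-2-hydroxy-3-(3-phenylpropanoyl)phenyl]-3-phenylpropanoate | COC(=O)C[C@@H](c1ccccc1)c1c(OCC)cc(OCC)c(C(=O)CCc2ccccc2)c1O
F4 | step 7 | (3S)-3-[3-(1-{[tert-butyl(dimethyl)silyl]oxy}-3-phenylpropyl)-4,6-diethoxy-2-hydroxyphenyl]-3-phenylpropanoic acid | OC(=O)C[C@@H](c1ccccc1)c1c(OCC)cc(OCC)c(C(O[Si](C)(C)C(C)(C)C)CCc2ccccc2)c1O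
F5 | step 1 | racemic 5-methoxy-5-oxo-3-phenylpentanoic acid | COC(=O)CC(c1ccccc1)CC(=O)O
F6 | step 1 | 1-phenylethylammonium (3S)-5-methoxy-5-oxo-3-phenylpentanoate (hand of the amine not drawn) | COC(=O)C[C@@H](c1ccccc1)CC(=O)[O-].CC([NH3+])c1ccccc1
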